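**Retrosynthetic overview**
1. Last bond: C5'–C6' of the hydroxy-ketone arm, by a catalyst-controlled syn aldol of butan-2-one onto a lactone-bearing 2,4-dienal (sets the OH/CH3 pair).
2. Dienal arm: C3–C1' bond by aldol addition–elimination of the lactone enolate to 3-ethoxymethacrolein (trans to the β-methyl), then a two-carbon Wittig homologation.
3. γ-Lactone (the only ring, closed mid-route): oxidative lactonisation of a 1,4-diol obtained by hydroboration of an anti homoallylic alcohol; its C4/C5 pair comes from a chiral-phosphoric-acid crotylboration of the western dienal.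
4. Western dienal: cross-metathesis plus Wittig from (R)-3-methylhept-1-ene, whose stereocenter comes from a copper-catalysed asymmetric allylic methylation of achiral (E)-1-bromohept-2-ene.

Assumption: the catalyst enantiomers named ((R,R)-Taniaphos, (S)-TRIP, the (1S,2S)-diamine) are those expected by analogy with the closest precedents to give the drawn products; if a test run shows the opposite sense, the mirror-image catalyst is used.

**Step 1**
Reactants: 1 (E)-hept-2-en-1-ol
Product: 2 (E)-1-bromohept-2-ene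
Conditions: PBr3 (0.4 equiv), Et2O, −10 → 0 °C
Reagents that add atoms: phosphorus tribromide, BrP(Br)Br
Why: Alcohol-to-bromide substitution with PBr3 proceeds by SN2 displacement of the phosphite ester at the primary allylic carbon, so the E alkene is kept and no stereocenter is involved.

**Step 2**
Reactants: 2 (E)-1-bromohept-2-ene; 3 methylmagnesium bromide
Product: 4 (3R)-3-methylhept-1-ene
Conditions: MeMgBr (1.2 equiv), CuBr·SMe2 (1 mol%), (R,R)-Taniaphos (1.1 mol%), CH2Cl2, −75 °C; volatile product carried on as its CH2Cl2 solution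
Reagents that add atoms: methylmagnesium bromide (3), C[Mg]Br
Why: Copper-catalysed asymmetric allylic alkylation (SN2' substitution): the Taniaphos-bound methylcopper species attacks the γ-carbon of the allyl bromide to give the branched terminal alkene, and the chiral ligand sets the (R) methyl-bearing stereocenter.

**Step 3**
Reactants: 4 (3R)-3-methylhept-1-ene; 5 (E)-but-2-enal
Product: 6 (2E,4R)-4-methyloct-2-enal
Conditions: (E)-but-2-enal (5 equiv), second-generation Grubbs catalyst (3 mol%), CH2Cl2, 40 °C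
Reagents that add atoms: (E)-but-2-enal (5), C/C=C/C=O
Why: Olefin cross-metathesis between a terminal alkene and an electron-poor enal partner is selective for the E cross-product with loss of propene and does not touch the allylic stereocenter.

**Step 4**
Reactants: 6 (2E,4R)-4-methyloct-2-enal; 7 2-(triphenylphosphoranylidene)propanal
Product: 8 (2E,4E,6R)-2,6-dimethyldeca-2,4-dienal
Conditions: 7 (1.3 equiv), toluene, 90 °C
Reagents that add atoms: 2-(triphenylphosphoranylidene)propanal (7), CC(C=O)=P(c1ccccc1)(c1ccccc1)c1ccccc1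
Why: Wittig olefination with a stabilised α-methyl formyl ylide gives the E trisubstituted alkene, and the α-branched product enal does not react further.

**Step 5**
Reactants: 8 (2E,4E,6R)-2,6-dimethyldeca-2,4-dienal; 9 (E)-crotylboronic acid pinacol ester
Product: 11 (3S,4S,5E,7E,9R)-3,5,9-trimethyltrideca-1,5,7-trien-4-ol, via pinacol borate ester 10 (not isolated)
Conditions: 9 (1.3 equiv), (S)-TRIP [(S)-3,3'-bis(2,4,6-triisopropylphenyl)-1,1'-binaphthyl-2,2'-diyl hydrogen phosphate] (5 mol%), 4 Å MS, toluene, −30 °C; aq. NaHCO3 work-up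
Reagents that add atoms: (E)-crotylboronic acid pinacol ester (9), C/C=C/CB1OC(C)(C)C(C)(C)O1
Why: Chiral-phosphoric-acid-catalysed crotylboration through a closed chair (Zimmerman–Traxler-type) transition state turns the E geometry of the boronate into the anti methyl/hydroxyl relationship, while (S)-TRIP, hydrogen-bonded to the boronate oxygen and the formyl hydrogen, selects the aldehyde face and so sets both the (3S) and (4S) centers.

**Step 6**
Reactants: 11 (3S,4S,5E,7E,9R)-3,5,9-trimethyltrideca-1,5,7-trien-4-ol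
Product: 13 (3S,4S,5E,7E,9R)-3,5,9-trimethyltrideca-5,7-diene-1,4-diol, via B-alkyl-9-BBN adduct 12 (not isolated)
Conditions: 9-BBN (1.5 equiv), THF, 0 °C → rt; then NaOH, H2O2, 0 °C
Reagents that add atoms: hydrogen peroxide, OO (oxygen of the new hydroxyl); 9-BBN, B1C2CCCC1CCC2 (boron in 12 only)
Why: Hydroboration–oxidation: 9-BBN adds anti-Markovnikov to the monosubstituted alkene far faster than to the hindered conjugated diene, and alkaline peroxide replaces boron by hydroxyl with no change at the stereocenters.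

**Step 7**
Reactants: 13 (3S,4S,5E,7E,9R)-3,5,9-trimethyltrideca-5,7-diene-1,4-diol
Product: 16 (4S,5S)-4-methyl-5-[(2E,4E,6R)-6-methyldeca-2,4-dien-2-yl]oxolan-2-one, via hydroxy aldehyde 14 (not isolated), via lactol 15 (not isolated)
Conditions: TEMPO (20 mol%), PhI(OAc)2 (2.5 equiv), CH2Cl2, rt
Reagents that add atoms: none
Why: TEMPO/PhI(OAc)2 oxidative lactonisation: the oxoammonium salt oxidises the primary alcohol, the aldehyde is trapped by the C4 hydroxyl as a lactol, and a second oxidation gives the γ-lactone, whose 4,5-trans arrangement is inherited from the anti diol.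

**Step 8**
Reactants: 16 (4S,5S)-4-methyl-5-[(2E,4E,6R)-6-methyldeca-2,4-dien-2-yl]oxolan-2-one; 17 (E)-3-ethoxy-2-methylprop-2-enal
Product: 20 (2E)-2-methyl-3-[(3S,4S,5S)-4-methyl-5-[(2E,4E,6R)-6-methyldeca-2,4-dien-2-yl]-2-oxooxolan-3-yl]prop-2-enal, via lithium enolate 18 (not isolated), via lithium aldolate 19 (not isolated)
Conditions: LiN(iPr)2 (1.1 equiv, commercial solution), THF, −78 °C; 17 (1.3 equiv), −78 °C; then 0.5 M aq. HCl, 0 °C → rt
Reagents that add atoms: (E)-3-ethoxy-2-methylprop-2-enal (17), CCO/C=C(\C)C=O (four carbons); water, O (oxygen of the new formyl group)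
Why: Aldol addition of the lithium enolate to the formyl group of the vinylogous formate followed by acid-induced loss of water and ethanol through an allylic oxocarbenium ion (aldol addition–elimination, a vinylogous formylation) gives the E enal, and the new C3 center ends up trans to the C4 methyl because the electrophile approaches anti to that methyl and this acidic position equilibrates to the more stable all-trans lactone.

**Step 9**
Reactants: 20 (2E)-2-methyl-3-[(3S,4S,5S)-4-methyl-5-[(2E,4E,6R)-6-methyldeca-2,4-dien-2-yl]-2-oxooxolan-3-yl]prop-2-enal; 21 (triphenylphosphoranylidene)acetaldehyde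
Product: 22 (2E,4E)-4-methyl-5-[(3S,4S,5S)-4-methyl-5-[(2E,4E,6R)-6-methyldeca-2,4-dien-2-yl]-2-oxooxolan-3-yl]penta-2,4-dienal
Conditions: 21 (1.3 equiv), toluene, 80 °C
Reagents that add atoms: (triphenylphosphoranylidene)acetaldehyde (21), O=CC=P(c1ccccc1)(c1ccccc1)c1ccccc1
Why: Wittig olefination with the stabilised formylmethylene ylide is E-selective and runs without added base, so the base-sensitive C3 center is not disturbed.

**Step 10**
Reactants: 22 (2E,4E)-4-methyl-5-[(3S,4S,5S)-4-methyl-5-[(2E,4E,6R)-6-methyldeca-2,4-dien-2-yl]-2-oxooxolan-3-yl]penta-2,4-dienal; 23 butan-2-one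
Product: 24 (3S,4S,5S)-3-[(1E,3E,5S,6R)-5-hydroxy-2,6-dimethyl-7-oxoocta-1,3-dien-1-yl]-4-methyl-5-[(2E,4E,6R)-6-methyldeca-2,4-dien-2-yl]oxolan-2-one (CNP0320265.2)
Conditions: butan-2-one (20 equiv, co-solvent), (1S,2S)-N1,N1-dipropylcyclohexane-1,2-diamine (20 mol%), TfOH (20 mol%), 3-nitrobenzoic acid (20 mol%), slow addition of 22, 20 °C
Reagents that add atoms: butan-2-one (23), CCC(C)=O
Why: Proposed new method: the primary amine of the chiral diamine condenses with the ethyl side of butan-2-one to give the more substituted Z-enamine while its protonated tertiary amine hydrogen-bonds the dienal carbonyl, so that carbon–carbon bond formation runs through a cyclic nine-membered transition state that enforces 1,2-addition (not conjugate addition) on one aldehyde face and gives the syn (5S,6R) aldol under catalyst control, with excess ketone and slow dienal addition keeping the amine away from iminium formation with the dienal; the closest known reaction type is the primary-amine-catalysed, syn-selective branched aldol of butan-2-one with aromatic aldehydes, which has not been shown for conjugated dienals or next to an epimerisable α-alkenyl lactone.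

**Compound list**
1 | (E)-hept-2-en-1-ol | CCCC/C=C/CO | starting material
2 | (E)-1-bromohept-2-ene | CCCC/C=C/CBr | intermediate
3 | methylmagnesium bromide | C[Mg]Br | starting material
4 | (3R)-3-methylhept-1-ene | CCCC[C@@H](C)C=C | intermediate
5 | (E)-but-2-enal (crotonaldehyde) | C/C=C/C=O | starting material
6 | (2E,4R)-4-methyloct-2-enal | CCCC[C@@H](C)/C=C/C=O | intermediate
7 | 2-(triphenylphosphoranylidene)propanal | CC(C=O)=P(c1ccccc1)(c1ccccc1)c1ccccc1 | starting material
8 | (2E,4E,6R)-2,6-dimethyldeca-2,4-dienal | CCCC[C@@H](C)/C=C/C=C(\C)C=O | intermediate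
9 | (E)-crotylboronic acid pinacol ester, 2-[(2E)-but-2-en-1-yl]-4,4,5,5-tetramethyl-1,3,2-dioxaborolane | C/C=C/CB1OC(C)(C)C(C)(C)O1 | starting material
10 | 4,4,5,5-tetramethyl-2-{[(3S,4S,5E,7E,9R)-3,5,9-trimethyltrideca-1,5,7-trien-4-yl]oxy}-1,3,2-dioxaborolane | CCCC[C@@H](C)/C=C/C=C(\C)[C@@H](OB1OC(C)(C)C(C)(C)O1)[C@@H](C)C=C | intermediate
11 | (3S,4S,5E,7E,9R)-3,5,9-trimethyltrideca-1,5,7-trien-4-ol | CCCC[C@@H](C)/C=C/C=C(\C)[C@@H](O)[C@@H](C)C=C | intermediate
12 | (3S,4S,5E,7E,9R)-1-(9-borabicyclo[3.3.1]nonan-9-yl)-3,5,9-trimethyltrideca-5,7-dien-4-ol | CCCC[C@@H](C)/C=C/C=C(\C)[C@@H](O)[C@@H](C)CCB1C2CCCC1CCC2 | intermediate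
13 | (3S,4S,5E,7E,9R)-3,5,9-trimethyltrideca-5,7-diene-1,4-diol | CCCC[C@@H](C)/C=C/C=C(\C)[C@@H](O)[C@@H](C)CCO | intermediate
14 | (3S,4S,5E,7E,9R)-4-hydroxy-3,5,9-trimethyltrideca-5,7-dienal | CCCC[C@@H](C)/C=C/C=C(\C)[C@@H](O)[C@@H](C)CC=O | intermediate
15 | (4S,5S)-4-methyl-5-[(2E,4E,6R)-6-methyldeca-2,4-dien-2-yl]oxolan-2-ol (anomer mixture) | CCCC[C@@H](C)/C=C/C=C(\C)[C@H]1OC(O)C[C@@H]1C | intermediate
16 | (4S,5S)-4-methyl-5-[(2E,4E,6R)-6-methyldeca-2,4-dien-2-yl]oxolan-2-one | CCCC[C@@H](C)/C=C/C=C(\C)[C@H]1OC(=O)C[C@@H]1C | intermediate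
17 | (E)-3-ethoxy-2-methylprop-2-enal (3-ethoxymethacrolein) | CCO/C=C(\C)C=O | starting material
18 | lithium (4S,5S)-4-methyl-5-[(2E,4E,6R)-6-methyldeca-2,4-dien-2-yl]-4,5-dihydrofuran-2-olate | CCCC[C@@H](C)/C=C/C=C(\C)[C@H]1OC([O-])=C[C@@H]1C.[Li+] | intermediate
19 | lithium (2E)-3-ethoxy-2-methyl-1-[(3R,4S,5S)-4-methyl-5-[(2E,4E,6R)-6-methyldeca-2,4-dien-2-yl]-2-oxooxolan-3-yl]prop-2-en-1-olate (mixture at the alkoxide carbon) | CCCC[C@@H](C)/C=C/C=C(\C)[C@H]1OC(=O)[C@@H](C([O-])/C(C)=C/OCC)[C@@H]1C.[Li+] | intermediate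
20 | (2E)-2-methyl-3-[(3S,4S,5S)-4-methyl-5-[(2E,4E,6R)-6-methyldeca-2,4-dien-2-yl]-2-oxooxolan-3-yl]prop-2-enal | CCCC[C@@H](C)/C=C/C=C(\C)[C@H]1OC(=O)[C@@H](/C=C(C)/C=O)[C@@H]1C | intermediate
21 | (triphenylphosphoranylidene)acetaldehyde | O=CC=P(c1ccccc1)(c1ccccc1)c1ccccc1 | starting material
22 | (2E,4E)-4-methyl-5-[(3S,4S,5S)-4-methyl-5-[(2E,4E,6R)-6-methyldeca-2,4-dien-2-yl]-2-oxooxolan-3-yl]penta-2,4-dienal | CCCC[C@@H](C)/C=C/C=C(\C)[C@H]1OC(=O)[C@@H](/C=C(C)/C=C/C=O)[C@@H]1C | intermediate
23 | butan-2-one | CCC(C)=O | starting material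
24 | (3S,4S,5S)-3-[(1E,3E,5S,6R)-5-hydroxy-2,6-dimethyl-7-oxoocta-1,3-dien-1-yl]-4-methyl-5-[(2E,4E,6R)-6-methyldeca-2,4-dien-2-yl]oxolan-2-one | CCCC[C@@H](C)/C=C/C=C(\C)[C@H]1OC(=O)[C@@H](/C=C(C)/C=C/[C@H](O)[C@@H](C)C(C)=O)[C@@H]1C | target

**Step count**
Total steps: 10. Longest linear sequence: 10 (1 → 24, fully linear, no protecting groups).

**Three steps most likely to fail**

Step 10, the proposed new aldol. The amine may instead form an iminium ion with the dienal, which would open conjugate addition or deprotonation through C3, and the dienylic aldol may dehydrate. The fallback uses known chemistry, sets out from dienal 22 and comes back at target 24. Dienal 22 is treated with (Z)-crotylboronic acid pinacol ester and (R)-TRIP (5 mol%) in toluene at −30 °C, the established chiral-phosphoric-acid crotylboration of enals. This gives the pinacol borate ester of the syn homoallylic alcohol F1 (not isolated) and, after aqueous work-up, the syn homoallylic alcohol (3S,4S,5S)-3-[(1E,3E,5S,6S)-5-hydroxy-2,6-dimethylocta-1,3,7-trien-1-yl]-4-methyl-5-[(2E,4E,6R)-6-methyldeca-2,4-dien-2-yl]oxolan-2-one F2. Tsuji–Wacker oxidation of the terminal alkene of F2 (PdCl2 10 mol%, CuCl 1 equiv, O2, DMF/H2O, rt) then gives the methyl ketone 24. This costs one extra step.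

Step 8, the enolate addition to the vinylogous formate. The 1,2-addition may be slow or reversible, and the acid step may give the α-alkylidene lactone isomer. The fallback sets out from lactone 16 and comes back at enal 20. The lithium enolate 18 is added to methacrolein (THF, −78 °C) to give the aldol adduct (3R,4S,5S)-3-(1-hydroxy-2-methylprop-2-en-1-yl)-4-methyl-5-[(2E,4E,6R)-6-methyldeca-2,4-dien-2-yl]oxolan-2-one F3. Ph3SiOReO3 (2 mol%, Et2O, 0 °C) then moves the hydroxyl by 1,3-transposition to give the primary allylic alcohol (3S,4S,5S)-3-[(1E)-3-hydroxy-2-methylprop-1-en-1-yl]-4-methyl-5-[(2E,4E,6R)-6-methyldeca-2,4-dien-2-yl]oxolan-2-one F4. MnO2 (CH2Cl2, rt) oxidises F4 to 20.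

Step 9, the formylmethylene Wittig. The α-methyl enal is sluggish and the product dienal can be homologated a second time. The fallback sets out from enal 20 and comes back at dienal 22. Wittig reaction with N-methoxy-N-methyl-2-(triphenylphosphoranylidene)acetamide (CH2Cl2, 40 °C) gives the dienyl Weinreb amide (2E,4E)-N-methoxy-N,4-dimethyl-5-[(3S,4S,5S)-4-methyl-5-[(2E,4E,6R)-6-methyldeca-2,4-dien-2-yl]-2-oxooxolan-3-yl]penta-2,4-dienamide F5, which cannot react a second time. Cp2Zr(H)Cl (1.5 equiv, THF, rt) then reduces the amide of F5 to the aldehyde 22 in the presence of the lactone.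

**Further compounds**
F1 | step 10 | pinacol borate ester (O-Bpin derivative) of F2 | CCCC[C@@H](C)/C=C/C=C(\C)[C@H]1OC(=O)[C@@H](/C=C(C)/C=C/[C@H](OB2OC(C)(C)C(C)(C)O2)[C@@H](C)C=C)[C@@H]1C
F2 | step 10 | (3S,4S,5S)-3-[(1E,3E,5S,6S)-5-hydroxy-2,6-dimethylocta-1,3,7-trien-1-yl]-4-methyl-5-[(2E,4E,6R)-6-methyldeca-2,4-dien-2-yl]oxolan-2-one | CCCC[C@@H](C)/C=C/C=C(\C)[C@H]1OC(=O)[C@@H](/C=C(C)/C=C/[C@H](O)[C@@H](C)C=C)[C@@H]1C
F3 | step 8 | (3R,4S,5S)-3-(1-hydroxy-2-methylprop-2-en-1-yl)-4-methyl-5-[(2E,4E,6R)-6-methyldeca-2,4-dien-2-yl]oxolan-2-one (mixture at the carbinol carbon) | CCCC[C@@H](C)/C=C/C=C(\C)[C@H]1OC(=O)[C@@H](C(O)C(C)=C)[C@@H]1C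
F4 | step 8 | (3S,4S,5S)-3-[(1E)-3-hydroxy-2-methylprop-1-en-1-yl]-4-methyl-5-[(2E,4E,6R)-6-methyldeca-2,4-dien-2-yl]oxolan-2-one | CCCC[C@@H](C)/C=C/C=C(\C)[C@H]1OC(=O)[C@@H](/C=C(C)/CO)[C@@H]1C
F5 | step 9 | (2E,4E)-N-methoxy-N,4-dimethyl-5-[(3S,4S,5S)-4-methyl-5-[(2E,4E,6R)-6-methyldeca-2,4-dien-2-yl]-2-oxooxolan-3-yl]penta-2,4-dienamide | CCCC[C@@H](C)/C=C/C=C(\C)[C@H]1OC(=O)[C@@H](/C=C(C)/C=C/C(=O)N(C)OC)[C@@H]1C
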